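## The problem

The target is a biflavanone built from two (2S)-naringenin units, called flavanone 1 and flavanone 2 here. A diaryl ether joins them, running from the C4′ oxygen on ring B of flavanone 1 to C6 on ring A of flavanone 2. Each unit has one stereocentre, the benzylic carbinol carbon C2. The two centres lie far apart across the ether bridge and cannot steer one another, so each must be set separately by reagent control, and both must be (S). Both C2–O1 bonds are β to a ketone: base or hot acid opens ring C by E1cB to the 2′-hydroxychalcone, which recloses without facial preference. Every step after a ring C exists must therefore be near neutral, and the five phenols should be freed last under non-basic conditions. Ring A of flavanone 2 carries four oxygens (O1, C5–O, C6–O, C7–O) with the bridging oxygen wedged between two others. Routes through a symmetric phloroglucinol ring cannot tell C6 from C8, and the hindered diaryl ether needs forcing conditions that no flavanone would survive. The enabling feature is that in flavanone 2 the adjacent ring A carbons C8a and C4a carry O1 and the C4 carbonyl, with the oxygen-bearing C5 beside C4a and the bridging C6 oxygen beyond. This is the array left when an oxygen nucleophile adds to the remote carbon of a 3-alkoxyaryne and the aryl anion is acylated by a tethered ester. Flavanone 1 has the same C8a/C4a/C5 array, so one reaction type can close both rings C.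

## Retrosynthesis

**34 from 33.** The five phenolic O–H bonds are traced back to O–benzyl bonds in pentabenzyl ether 33. Benzyl is preferred to methyl (Lewis-acid cleavage of a 7-methoxy group risks ring opening), to silyl (fluoride is used in both annulations) and to acetal groups (acid is needed to unmask the aldehyde). The skeleton is unchanged. The forward hydrogenolysis must spare two aryl ketones and two benzylic C2–O1 bonds.

**33 from 26 and 30.** Ring C of flavanone 1 is opened at C8a–O1 and C4–C4a, giving the (S)-hydroxy ester 26 and the 3,5-bis(benzyloxy)benzyne precursor 30. Cutting C2–O1 instead (oxa-Michael closure of a chalcone) would give no control at C2 and would put flavanone 2 under equilibrating base. Cutting only C4–C4a (Friedel–Crafts) would require the aryl ether to be made first by substitution at an ionisable benzylic carbon. The double cut transfers a preformed stereocentre with its C–O bond intact and reduces ring A of flavanone 1 to a two-step derivative of phenol 1. The forward step must be regioselective (secured by the benzyloxy group beside the triple bond) and must not open flavanone 2.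

**26 from 21 via 25, 23 and 22.** The carbinol C–H bond is cut to give β-keto ester 25, and the C–C bond to the acetate unit is cut to give acid 23, which comes from aldehyde 22 and its dioxolane 21. A ketone hydrogenation is preferred to an acetate aldol on 22 because its facial selectivity is predictable and its conditions are non-basic. The forward hydrogenation must reduce the chelating β-keto ester and leave the chromanone carbonyl alone.

**21 from 14 and 18 (key disconnection).** Ring C of flavanone 2 is opened at C8a–O1 and C4–C4a, giving the 2-(trimethylsilyl)aryl triflate 14 and the (S)-hydroxy ester 18. This is the only cut that fixes the 6-aryloxy (rather than 8-aryloxy) pattern by the substitution of the aryne itself: the alkoxide adds remote from the flanking benzyloxy group. It also assembles the crowded tetraoxygenated ring without any acylation of a symmetric ring. Compound 14 holds all three ring A ether oxygens and the diaryl ether, with the aldehyde of the future flavanone 1 masked as a dioxolane; 18 is a two-step compound. The forward reaction needs a proton-free alkoxide so that the aryl anion is acylated and not protonated. For this reason 18 enters as its trimethylsilyl ether 19, made in the flask, and fluoride releases alkoxide and aryne 20 together.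

**18 from 15 and 16 via 17.** The carbinol C–H bond leads back to β-keto ester 17, and the C–C bond to the ester carbon leads back to 4′-(benzyloxy)acetophenone 15 and dimethyl carbonate 16. The stereocentre is thus set on a small, crystalline compound where enantiopurity can be checked and raised.

**14 from 10 via 11.** The C–Si and O–S bonds are traced to bromophenol 11 (O-silylation, bromine–lithium exchange, O-to-C silyl shift, triflation), and the C–Br bond to phenol 10. In 10 the two positions ortho to the hydroxyl are the only free ones and are equivalent, so bromination is unambiguous. The dioxolane is the one aldehyde mask that tolerates n-BuLi.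

**10 from 6 and 7 via 9 and 8.** The diaryl ether C–O bond is cut to phenol 6 and 4-fluorobenzaldehyde 7 (SNAr). Placing this step here, on a simple arene, is the point of the sequence: the phenoxide flanked by two benzyloxy groups needs hot carbonate, which is harmless before any ring C exists. The para oxygen, the later triflate oxygen, is held as an allyl ether; it survives base and acid and leaves in step 6 under neutral conditions without touching the benzyl ethers.

**6 from 1 via 4 and 3.** The phenolic C–O bond of 6 is traced to the formyl C–C bond of aldehyde 4 (Dakin-type oxidation). Aldehyde 3 comes from formylation of 3,5-bis(benzyloxy)phenol 1 para to the hydroxyl. This introduces the fourth ring oxygen at the carbon between the two benzyloxy groups and differentiates it from the para oxygen in one stroke.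

**30 from 1 via 27.** The same silyl triflate construction is applied to phenol 1 after ortho-bromination to 27, so both rings A come from one starting material.

## Roads not taken

**Alternative 1:** double carbenoid C–H insertion. The cut removes both C2–C3 bonds at once. A bis(diazomethyl ketone) A2, with each diazo ketone ortho to a benzylic ether, would be decomposed by a chiral dirhodium tetracarboxylate such as Rh2(PTTL)4, as the single enantiomer that sets both centres (S); each carbenoid would insert into its O–CH2–aryl C–H bond to give the penta(tert-butyldimethylsilyl) ether A1.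
- Merits: both rings C and both stereocentres arise in one catalytic step from an achiral precursor, and the silyl ethers come off without hydrogenation. In step count and in convergence this road is better than the adopted plan.
- Weak points: closing ring C requires a 1,6-insertion by an acceptor-only carbenoid, while the ether oxygen itself sits in the 1,5-position. Oxonium ylide formation followed by a 1,2-benzyl shift to a 2-benzylbenzofuran-3-one is the expected competitor. Acceptor-only carbenoids also dimerise and give modest enantiocontrol, and here the catalyst would have to control two independent events. A2 still needs the same tetraoxygenated ring and hindered diaryl ether.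
- Comparison: the adopted plan is longer, but it takes each stereocentre from a ketone hydrogenation of known sense and uses ring closures whose regiochemistry is dictated by the substrate.

**Alternative 2:** enzymatic construction of ring A of flavanone 1. The cut removes C4–C4a, C5–C6, C7–C8 and C4a–C8a. The cinnamic acid A4, carried on the C6 oxygen of finished flavanone 2, would be activated by a coumarate CoA ligase and extended by chalcone synthase (a type three polyketide synthase) with three malonyl units to chalcone A3. A chalcone isomerase would then have to close ring C.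
- Merits: no protecting groups, the phloroglucinol pattern is delivered without any regiochemical question, and an isomerase would set C2 as (S) under neutral aqueous conditions. In protecting-group economy and mildness this road is better than the adopted plan.
- Weak points: both enzymes are shaped for p-coumarate, and a starter carrying a whole flavanone on its para oxygen may not be accepted. Without the isomerase the chalcone closes as a mixture of C2 epimers. The difficult half of the molecule, the tetraoxygenated ring A of flavanone 2 with its hindered ether and its own stereocentre, has to be made chemically beforehand.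
- Comparison: the adopted plan solves both flavanones with one reaction type and does not depend on enzyme tolerance of an unnatural substrate.

**Alternative 3:** ring B by diene–alkyne cycloaddition. The cut removes two bonds of ring B of flavanone 1. The (S)-2-ethynylchromanone A6 and the 2-aryloxybuta-1,3-diene A7 would combine under CoBr2(dppe), zinc and ZnI2 to the 1,4-cyclohexadiene A5, which must then be dehydrogenated to the arene.
- Merits: two complete halves are joined late under neutral conditions, and no SNAr on a hindered phenoxide is needed. In convergence this road is better than the adopted, largely linear plan.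
- Weak points: a benzene ring that can be bought is built instead. The stereocentre of A6 becomes a propargylic ether next to an enolisable ketone, which is hard to make and hold enantiopure. The dienyl ether on the crowded C6 oxygen of A7 has no simple preparation. The final oxidation (for example with DDQ) is also the reagent type that dehydrogenates flavanones to flavones.
- Comparison: the adopted plan accepts a longer linear sequence but keeps every stereocentre in a robust benzylic carbinol and every redox step away from ring C.

Key step: step 11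

Assumption: 3,5-bis(benzyloxy)phenol 1 is taken as a catalogue compound; if it had to be made, one statistical benzylation of phloroglucinol (BnBr, K2CO3, DMF) supplies it.

## Route

Step 1
Reactants: 1 3,5-bis(benzyloxy)phenol
Product: 3 2,6-bis(benzyloxy)-4-hydroxybenzaldehyde, via iminium chloride 2 (not isolated)
Conditions: POCl3, DMF, MeCN, 0 °C to rt; then H2O, 50 °C
Reagents that add atoms: N,N-dimethylformamide, CN(C)C=O; water, O
Why: Vilsmeier–Haack formylation; as with 3,5-dimethoxyphenol the chloroiminium ion should enter mainly para to the free hydroxyl, between the two ethers, and the hydrogen-bonded ortho isomer is removed by crystallisation or chromatography.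

Step 2
Reactants: 3 2,6-bis(benzyloxy)-4-hydroxybenzaldehyde
Product: 4 4-(allyloxy)-2,6-bis(benzyloxy)benzaldehyde
Conditions: allyl bromide, K2CO3, DMF, rt
Reagents that add atoms: allyl bromide, C=CCBr
Why: Williamson etherification of the only free phenol; the allyl ether tolerates peracid for a short time, hot carbonate and acid, and is later removed under neutral conditions in the presence of benzyl ethers.

Step 3
Reactants: 4 4-(allyloxy)-2,6-bis(benzyloxy)benzaldehyde
Product: 6 4-(allyloxy)-2,6-bis(benzyloxy)phenol, via aryl formate 5 (not isolated)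
Conditions: mCPBA, CH2Cl2, 0 °C to rt; then K2CO3 (cat.), MeOH, 0 °C, under argon
Reagents that add atoms: 3-chloroperoxybenzoic acid, OOC(=O)c1cccc(Cl)c1
Why: Dakin-type Baeyer–Villiger oxidation; the 2,4,6-trioxygenated aryl group migrates readily, the monosubstituted allyl double bond is epoxidised much more slowly, and mild methanolysis of formate 5 frees the phenol between the two benzyloxy groups.

Step 4
Reactants: 6 4-(allyloxy)-2,6-bis(benzyloxy)phenol; 7 4-fluorobenzaldehyde
Product: 8 4-[4-(allyloxy)-2,6-bis(benzyloxy)phenoxy]benzaldehyde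
Conditions: K2CO3, DMF (degassed), 110 °C
Reagents that add atoms: none
Why: Nucleophilic aromatic substitution (addition–elimination) on the para-formyl-activated fluoroarene; 2,6-dialkoxyphenoxides are known to react this way, and the temperature is far below that of an aryl allyl ether Claisen rearrangement.

Step 5
Reactants: 8 4-[4-(allyloxy)-2,6-bis(benzyloxy)phenoxy]benzaldehyde
Product: 9 2-{4-[4-(allyloxy)-2,6-bis(benzyloxy)phenoxy]phenyl}-1,3-dioxolane
Conditions: HOCH2CH2OH, TsOH (cat.), toluene, reflux, Dean–Stark
Reagents that add atoms: ethylene glycol, OCCO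
Why: Acid-catalysed acetalisation with removal of water; the dioxolane masks the aldehyde against n-BuLi in step 8 and against alkoxide in step 11.

Step 6
Reactants: 9 2-{4-[4-(allyloxy)-2,6-bis(benzyloxy)phenoxy]phenyl}-1,3-dioxolane
Product: 10 3,5-bis(benzyloxy)-4-[4-(1,3-dioxolan-2-yl)phenoxy]phenol
Conditions: Pd(PPh3)4 (5 mol %), morpholine, THF, rt
Reagents that add atoms: none
Why: Tsuji–Trost deallylation; zerovalent palladium ionises the aryl allyl ether and morpholine takes up the allyl group, while benzyl ethers and the dioxolane are inert.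

Step 7
Reactants: 10 3,5-bis(benzyloxy)-4-[4-(1,3-dioxolan-2-yl)phenoxy]phenol
Product: 11 2-bromo-3,5-bis(benzyloxy)-4-[4-(1,3-dioxolan-2-yl)phenoxy]phenol
Conditions: NBS (1.0 equiv), CH2Cl2, −78 to 0 °C
Reagents that add atoms: N-bromosuccinimide, O=C1CCC(=O)N1Br
Why: Electrophilic aromatic bromination; the two positions ortho to the hydroxyl are the only free ones on the activated ring and are equivalent by symmetry, and no HBr is formed, so the acetal is safe.

Step 8
Reactants: 11 2-bromo-3,5-bis(benzyloxy)-4-[4-(1,3-dioxolan-2-yl)phenoxy]phenol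
Product: 14 3,5-bis(benzyloxy)-4-[4-(1,3-dioxolan-2-yl)phenoxy]-2-(trimethylsilyl)phenyl trifluoromethanesulfonate, via aryl trimethylsilyl ether 12 (not isolated), via lithium 2-silylphenoxide 13 (not isolated)
Conditions: HMDS, THF, 70 °C, evaporate; n-BuLi, THF, −100 to −80 °C; Tf2O, −100 °C
Reagents that add atoms: hexamethyldisilazane, C[Si](C)(C)N[Si](C)(C)C; trifluoromethanesulfonic anhydride, O=S(=O)(OS(=O)(=O)C(F)(F)F)C(F)(F)F
Why: O-silylation, bromine–lithium exchange, anionic 1,3 O-to-C silyl shift (retro-Brook rearrangement) and O-triflation, the standard route to 2-(trimethylsilyl)aryl triflates, known for the closely related 3,5-dialkoxy case; THF itself survives Tf2O at this temperature, so the dioxolane should as well.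

Step 9
Reactants: 15 4′-(benzyloxy)acetophenone; 16 dimethyl carbonate
Product: 17 methyl 3-[4-(benzyloxy)phenyl]-3-oxopropanoate
Conditions: NaH, THF, reflux; aq. HCl
Reagents that add atoms: none
Why: Crossed Claisen condensation (C-methoxycarbonylation of the ketone enolate), driven to completion by deprotonation of the β-keto ester formed.

Step 10
Reactants: 17 methyl 3-[4-(benzyloxy)phenyl]-3-oxopropanoate
Product: 18 methyl (S)-3-[4-(benzyloxy)phenyl]-3-hydroxypropanoate
Conditions: H2 (30 bar), [RuCl(p-cymene)((R)-SEGPHOS)]Cl (1 mol %), MeOH, 50 °C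
Reagents that add atoms: none
Why: Noyori asymmetric hydrogenation of a β-keto ester through its chelated ruthenium complex; the (R)-configured diphosphine should deliver hydrogen to the face that gives the (R)-alcohol from methyl acetoacetate, which for an aryl keto ester carries the (S) descriptor because aryl outranks CH2CO2Me; the solid product can be recrystallised to raise enantiopurity.

Step 11
Reactants: 18 methyl (S)-3-[4-(benzyloxy)phenyl]-3-hydroxypropanoate; 14 3,5-bis(benzyloxy)-4-[4-(1,3-dioxolan-2-yl)phenoxy]-2-(trimethylsilyl)phenyl trifluoromethanesulfonate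
Product: 21 (S)-5,7-bis(benzyloxy)-2-[4-(benzyloxy)phenyl]-6-[4-(1,3-dioxolan-2-yl)phenoxy]chroman-4-one, via trimethylsilyl ether 19 (not isolated), via aryne 20 (not isolated)
Conditions: 18 (1.5 equiv), HMDS, TMSCl (cat.), THF, 50 °C, evaporate with toluene; then 14, CsF (1.1 equiv), 18-crown-6, THF, 0 °C to rt; pH 7 buffer
Reagents that add atoms: none
Why: Proposed new method: fluoride frees the cesium alkoxide from silyl ether 19 and triggers 1,2-elimination of 14 to the 3,4,5-trioxygenated aryne 20, so that nucleophile and aryne meet in a proton-free medium. The alkoxide adds to the aryne carbon remote from the flanking benzyloxy group, the more electrophilic terminus of a 3-alkoxyaryne, which puts the aryl anion at the future C4a beside the inductively stabilising C5 oxygen. This anion attacks the tethered methyl ester in a 6-exo-trig acyl substitution and expels methoxide, forming C8a–O1 and C4–C4a and closing ring C in a formal [4+2] annulation. The methoxide is taken up by silicon (as MeOSiMe3, from 19 or 14), which is why about one equivalent of fluoride is enough and no strong base is left to open the new flavanone by E1cB. The closest known reaction types are the fluoride-mediated annulation of arynes with salicylate esters to xanthones and the insertion of arynes into carboxylic acids that leads to chromanones; a secondary aliphatic alkoxide on an sp3 tether has not been shown in this role. No stereocentre is formed: the C2–O bond of 18 stays intact and no chalcone intervenes, so the (S) configuration set in step 10 is carried over. The step needs oxygen at C8a and acyl at C4a (the 6-aryloxy, not the 8-aryloxy, product), which the benzyloxy group next to the triple bond secures, and acyl trapping ahead of protonation, which the silyl ether (no free OH) and THF (no acidic C–H as in MeCN) secure.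

Step 12
Reactants: 21 (S)-5,7-bis(benzyloxy)-2-[4-(benzyloxy)phenyl]-6-[4-(1,3-dioxolan-2-yl)phenoxy]chroman-4-one
Product: 22 4-{[(S)-5,7-bis(benzyloxy)-2-[4-(benzyloxy)phenyl]-4-oxochroman-6-yl]oxy}benzaldehyde
Conditions: 1 M aq. HCl, THF, rt
Reagents that add atoms: water, O
Why: Acid-catalysed acetal hydrolysis of an aryl dioxolane; flavanones and aryl benzyl ethers are stable to dilute acid at room temperature.

Step 13
Reactants: 22 4-{[(S)-5,7-bis(benzyloxy)-2-[4-(benzyloxy)phenyl]-4-oxochroman-6-yl]oxy}benzaldehyde
Product: 23 4-{[(S)-5,7-bis(benzyloxy)-2-[4-(benzyloxy)phenyl]-4-oxochroman-6-yl]oxy}benzoic acid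
Conditions: NaClO2, NaH2PO4, 2-methyl-2-butene, t-BuOH/THF/H2O, rt
Reagents that add atoms: sodium chlorite, [Na+].[O-]Cl=O
Why: Pinnick oxidation in a weakly acidic buffer; 2-methyl-2-butene removes HOCl before it can chlorinate the electron-rich rings, and nothing basic touches ring C.

Step 14
Reactants: 23 4-{[(S)-5,7-bis(benzyloxy)-2-[4-(benzyloxy)phenyl]-4-oxochroman-6-yl]oxy}benzoic acid
Product: 25 methyl 3-(4-{[(S)-5,7-bis(benzyloxy)-2-[4-(benzyloxy)phenyl]-4-oxochroman-6-yl]oxy}phenyl)-3-oxopropanoate, via acyl imidazolide 24 (not isolated)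
Conditions: CDI, THF, rt; then KO2CCH2CO2Me, MgCl2, Et3N, THF, rt to 40 °C; aq. HCl
Reagents that add atoms: potassium methyl malonate, COC(=O)CC(=O)[O-].[K+]
Why: Masamune–Brooks homologation; the magnesium enolate of the malonate half-ester is C-acylated by acyl imidazolide 24 and decarboxylates on work-up, under conditions too mild to enolise the chromanone.

Step 15
Reactants: 25 methyl 3-(4-{[(S)-5,7-bis(benzyloxy)-2-[4-(benzyloxy)phenyl]-4-oxochroman-6-yl]oxy}phenyl)-3-oxopropanoate
Product: 26 methyl (S)-3-(4-{[(S)-5,7-bis(benzyloxy)-2-[4-(benzyloxy)phenyl]-4-oxochroman-6-yl]oxy}phenyl)-3-hydroxypropanoate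
Conditions: H2 (30 bar), [RuCl(p-cymene)((R)-SEGPHOS)]Cl (2 mol %), MeOH/CH2Cl2, 50 °C
Reagents that add atoms: none
Why: Noyori asymmetric hydrogenation with the same ligand and the same sense as in step 10, the distant stereocentre having no say; the chelating β-keto ester is reduced while the non-chelating, doubly ortho-substituted chromanone carbonyl and the benzyl ethers are not substrates for this catalyst.

Step 16
Reactants: 1 3,5-bis(benzyloxy)phenol
Product: 27 2-bromo-3,5-bis(benzyloxy)phenol
Conditions: NBS (1.0 equiv), i-Pr2NH (10 mol %), CH2Cl2, −78 to 0 °C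
Reagents that add atoms: N-bromosuccinimide, O=C1CCC(=O)N1Br
Why: Amine-mediated ortho-bromination of a phenol (delivery of bromine from a hydrogen-bonded N-bromoamine); two equivalent ortho positions compete with one para position, and the 4-bromo isomer is removed by chromatography.

Step 17
Reactants: 27 2-bromo-3,5-bis(benzyloxy)phenol
Product: 30 3,5-bis(benzyloxy)-2-(trimethylsilyl)phenyl trifluoromethanesulfonate, via aryl trimethylsilyl ether 28 (not isolated), via lithium 2-silylphenoxide 29 (not isolated)
Conditions: HMDS, THF, 70 °C, evaporate; n-BuLi, THF, −100 to −80 °C; Tf2O, −100 °C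
Reagents that add atoms: hexamethyldisilazane, C[Si](C)(C)N[Si](C)(C)C; trifluoromethanesulfonic anhydride, O=S(=O)(OS(=O)(=O)C(F)(F)F)C(F)(F)F
Why: The same silylation, retro-Brook rearrangement and triflation sequence as in step 8, here on the substrate class for which it is established.

Step 18
Reactants: 26 methyl (S)-3-(4-{[(S)-5,7-bis(benzyloxy)-2-[4-(benzyloxy)phenyl]-4-oxochroman-6-yl]oxy}phenyl)-3-hydroxypropanoate; 30 3,5-bis(benzyloxy)-2-(trimethylsilyl)phenyl trifluoromethanesulfonate
Product: 33 (S)-5,7-bis(benzyloxy)-2-[4-(benzyloxy)phenyl]-6-{4-[(S)-5,7-bis(benzyloxy)-4-oxochroman-2-yl]phenoxy}chroman-4-one, via trimethylsilyl ether 31 (not isolated), via aryne 32 (not isolated)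
Conditions: HMDS, TMSCl (cat.), THF, 50 °C, evaporate with toluene; then 30 (1.5 equiv), CsF (1.2 equiv), 18-crown-6, THF, 0 °C to rt; pH 7 buffer
Reagents that add atoms: none
Why: Proposed new method: as in step 11, fluoride releases the alkoxide from 31 and the 3,5-bis(benzyloxy)benzyne 32 from 30, the alkoxide adds remote from the flanking benzyloxy group and the aryl anion closes ring C of flavanone 1 by 6-exo-trig attack on the methyl ester, the methoxide being absorbed as MeOSiMe3; the closest known reaction type is again the aryne annulation of salicylate esters to xanthones. The C2–O bond of 26 is not broken, so the (S) centre from step 15 is retained, and the near-stoichiometric fluoride is meant to keep flavanone 2 from base-induced ring opening.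

Step 19
Reactants: 33 (S)-5,7-bis(benzyloxy)-2-[4-(benzyloxy)phenyl]-6-{4-[(S)-5,7-bis(benzyloxy)-4-oxochroman-2-yl]phenoxy}chroman-4-one
Product: 34 (2S)-5,7-dihydroxy-2-(4-hydroxyphenyl)-6-{4-[(2S)-5,7-dihydroxy-4-oxochroman-2-yl]phenoxy}chroman-4-one
Conditions: H2 (1 atm), Pd/C (10 %), EtOAc/MeOH, rt, stopped after uptake of five equivalents
Reagents that add atoms: none
Why: Catalytic hydrogenolysis of five aryl benzyl ethers under neutral conditions, as is routine for benzyl-protected flavanones; neither stereocentre is touched as long as the benzylic C2–O1 bonds are not reduced.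

## Compound list

1 | 3,5-bis(benzyloxy)phenol | Oc1cc(OCc2ccccc2)cc(OCc2ccccc2)c1 | starting material
2 | N-[2,6-bis(benzyloxy)-4-hydroxybenzylidene]-N-methylmethanaminium chloride | C[N+](C)=Cc1c(OCc2ccccc2)cc(O)cc1OCc1ccccc1.[Cl-] | intermediate
3 | 2,6-bis(benzyloxy)-4-hydroxybenzaldehyde | O=Cc1c(OCc2ccccc2)cc(O)cc1OCc1ccccc1 | intermediate
4 | 4-(allyloxy)-2,6-bis(benzyloxy)benzaldehyde | O=Cc1c(OCc2ccccc2)cc(OCC=C)cc1OCc1ccccc1 | intermediate
5 | 4-(allyloxy)-2,6-bis(benzyloxy)phenyl formate | O=COc1c(OCc2ccccc2)cc(OCC=C)cc1OCc1ccccc1 | intermediate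
6 | 4-(allyloxy)-2,6-bis(benzyloxy)phenol | Oc1c(OCc2ccccc2)cc(OCC=C)cc1OCc1ccccc1 | intermediate
7 | 4-fluorobenzaldehyde | O=Cc1ccc(F)cc1 | starting material
8 | 4-[4-(allyloxy)-2,6-bis(benzyloxy)phenoxy]benzaldehyde | O=Cc1ccc(Oc2c(OCc3ccccc3)cc(OCC=C)cc2OCc2ccccc2)cc1 | intermediate
9 | 2-{4-[4-(allyloxy)-2,6-bis(benzyloxy)phenoxy]phenyl}-1,3-dioxolane | C=CCOc1cc(OCc2ccccc2)c(Oc2ccc(C3OCCO3)cc2)c(OCc2ccccc2)c1 | intermediate
10 | 3,5-bis(benzyloxy)-4-[4-(1,3-dioxolan-2-yl)phenoxy]phenol | Oc1cc(OCc2ccccc2)c(Oc2ccc(C3OCCO3)cc2)c(OCc2ccccc2)c1 | intermediate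
11 | 2-bromo-3,5-bis(benzyloxy)-4-[4-(1,3-dioxolan-2-yl)phenoxy]phenol | Oc1cc(OCc2ccccc2)c(Oc2ccc(C3OCCO3)cc2)c(OCc2ccccc2)c1Br | intermediate
12 | {2-bromo-3,5-bis(benzyloxy)-4-[4-(1,3-dioxolan-2-yl)phenoxy]phenoxy}trimethylsilane | C[Si](C)(C)Oc1cc(OCc2ccccc2)c(Oc2ccc(C3OCCO3)cc2)c(OCc2ccccc2)c1Br | intermediate
13 | lithium 3,5-bis(benzyloxy)-4-[4-(1,3-dioxolan-2-yl)phenoxy]-2-(trimethylsilyl)phenoxide | [Li+].[O-]c1cc(OCc2ccccc2)c(Oc2ccc(C3OCCO3)cc2)c(OCc2ccccc2)c1[Si](C)(C)C | intermediate
14 | 3,5-bis(benzyloxy)-4-[4-(1,3-dioxolan-2-yl)phenoxy]-2-(trimethylsilyl)phenyl trifluoromethanesulfonate | C[Si](C)(C)c1c(OS(=O)(=O)C(F)(F)F)cc(OCc2ccccc2)c(Oc2ccc(C3OCCO3)cc2)c1OCc1ccccc1 | intermediate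
15 | 4′-(benzyloxy)acetophenone | CC(=O)c1ccc(OCc2ccccc2)cc1 | starting material
16 | dimethyl carbonate | COC(=O)OC | starting material
17 | methyl 3-[4-(benzyloxy)phenyl]-3-oxopropanoate | COC(=O)CC(=O)c1ccc(OCc2ccccc2)cc1 | intermediate
18 | methyl (S)-3-[4-(benzyloxy)phenyl]-3-hydroxypropanoate | COC(=O)C[C@@H](c1ccc(OCc2ccccc2)cc1)O | intermediate
19 | methyl (S)-3-[4-(benzyloxy)phenyl]-3-(trimethylsilyloxy)propanoate | COC(=O)C[C@@H](c1ccc(OCc2ccccc2)cc1)O[Si](C)(C)C | intermediate
20 | 3,5-bis(benzyloxy)-4-[4-(1,3-dioxolan-2-yl)phenoxy]benzyne | C1#CC(OCc2ccccc2)=C(Oc2ccc(C3OCCO3)cc2)C(OCc2ccccc2)=C1 | intermediate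
21 | (S)-5,7-bis(benzyloxy)-2-[4-(benzyloxy)phenyl]-6-[4-(1,3-dioxolan-2-yl)phenoxy]chroman-4-one | O=C1C[C@@H](c2ccc(OCc3ccccc3)cc2)Oc2cc(OCc3ccccc3)c(Oc3ccc(C4OCCO4)cc3)c(OCc3ccccc3)c21 | intermediate
22 | 4-{[(S)-5,7-bis(benzyloxy)-2-[4-(benzyloxy)phenyl]-4-oxochroman-6-yl]oxy}benzaldehyde | O=Cc1ccc(Oc2c(OCc3ccccc3)cc3c(c2OCc2ccccc2)C(=O)C[C@@H](c2ccc(OCc4ccccc4)cc2)O3)cc1 | intermediate
23 | 4-{[(S)-5,7-bis(benzyloxy)-2-[4-(benzyloxy)phenyl]-4-oxochroman-6-yl]oxy}benzoic acid | OC(=O)c1ccc(Oc2c(OCc3ccccc3)cc3c(c2OCc2ccccc2)C(=O)C[C@@H](c2ccc(OCc4ccccc4)cc2)O3)cc1 | intermediate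
24 | (S)-5,7-bis(benzyloxy)-2-[4-(benzyloxy)phenyl]-6-[4-(1H-imidazole-1-carbonyl)phenoxy]chroman-4-one | O=C(n1ccnc1)c1ccc(Oc2c(OCc3ccccc3)cc3c(c2OCc2ccccc2)C(=O)C[C@@H](c2ccc(OCc4ccccc4)cc2)O3)cc1 | intermediate
25 | methyl 3-(4-{[(S)-5,7-bis(benzyloxy)-2-[4-(benzyloxy)phenyl]-4-oxochroman-6-yl]oxy}phenyl)-3-oxopropanoate | COC(=O)CC(=O)c1ccc(Oc2c(OCc3ccccc3)cc3c(c2OCc2ccccc2)C(=O)C[C@@H](c2ccc(OCc4ccccc4)cc2)O3)cc1 | intermediate
26 | methyl (S)-3-(4-{[(S)-5,7-bis(benzyloxy)-2-[4-(benzyloxy)phenyl]-4-oxochroman-6-yl]oxy}phenyl)-3-hydroxypropanoate | COC(=O)C[C@@H](c1ccc(Oc2c(OCc3ccccc3)cc3c(c2OCc2ccccc2)C(=O)C[C@@H](c2ccc(OCc4ccccc4)cc2)O3)cc1)O | intermediate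
27 | 2-bromo-3,5-bis(benzyloxy)phenol | Oc1cc(OCc2ccccc2)cc(OCc2ccccc2)c1Br | intermediate
28 | [2-bromo-3,5-bis(benzyloxy)phenoxy]trimethylsilane | C[Si](C)(C)Oc1cc(OCc2ccccc2)cc(OCc2ccccc2)c1Br | intermediate
29 | lithium 3,5-bis(benzyloxy)-2-(trimethylsilyl)phenoxide | [Li+].[O-]c1cc(OCc2ccccc2)cc(OCc2ccccc2)c1[Si](C)(C)C | intermediate
30 | 3,5-bis(benzyloxy)-2-(trimethylsilyl)phenyl trifluoromethanesulfonate | C[Si](C)(C)c1c(OS(=O)(=O)C(F)(F)F)cc(OCc2ccccc2)cc1OCc1ccccc1 | intermediate
31 | methyl (S)-3-(4-{[(S)-5,7-bis(benzyloxy)-2-[4-(benzyloxy)phenyl]-4-oxochroman-6-yl]oxy}phenyl)-3-(trimethylsilyloxy)propanoate | COC(=O)C[C@@H](c1ccc(Oc2c(OCc3ccccc3)cc3c(c2OCc2ccccc2)C(=O)C[C@@H](c2ccc(OCc4ccccc4)cc2)O3)cc1)O[Si](C)(C)C | intermediate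
32 | 3,5-bis(benzyloxy)benzyne | C1#CC(OCc2ccccc2)=CC(OCc2ccccc2)=C1 | intermediate
33 | (S)-5,7-bis(benzyloxy)-2-[4-(benzyloxy)phenyl]-6-{4-[(S)-5,7-bis(benzyloxy)-4-oxochroman-2-yl]phenoxy}chroman-4-one | O=C1C[C@@H](c2ccc(Oc3c(OCc5ccccc5)cc4c(c3OCc3ccccc3)C(=O)C[C@@H](c3ccc(OCc5ccccc5)cc3)O4)cc2)Oc2cc(OCc3ccccc3)cc(OCc3ccccc3)c21 | intermediate
34 | (2S)-5,7-dihydroxy-2-(4-hydroxyphenyl)-6-{4-[(2S)-5,7-dihydroxy-4-oxochroman-2-yl]phenoxy}chroman-4-one | O=C1C[C@@H](c2ccc(Oc3c(O)cc4c(c3O)C(=O)C[C@@H](c3ccc(O)cc3)O4)cc2)Oc2cc(O)cc(O)c21 | target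

## Step count and risks

Total step count: 19. Longest linear sequence: 15 steps (steps 1–8, 11–15, 18 and 19); steps 9–10 and 16–17 are side branches.

**Step 11 (key step, new method).** The most likely failures are three. The transient alkoxide may be lost by retro-aldol cleavage or β-elimination before it meets the aryne. The aryl anion may be protonated by adventitious proton sources, giving a simple aryl ether. The product may lose configurational integrity by fluoride- or methoxide-induced ring opening to the chalcone. The fallback uses known chemistry, sets out from bromophenol 11 and keto ester 17, and comes back at 21. Keto ester 17 is hydrogenated with the (S)-configured ligand to methyl (R)-3-[4-(benzyloxy)phenyl]-3-hydroxypropanoate F1. F1 is converted with Me(MeO)NH·HCl and i-PrMgCl into (R)-3-[4-(benzyloxy)phenyl]-3-hydroxy-N-methoxy-N-methylpropanamide F2. A Mitsunobu etherification of F2 with 11 (PPh3, DIAD) inverts the carbinol centre and gives the (S)-configured aryl ether amide F3. Bromine–lithium exchange on F3 (n-BuLi, THF, −78 °C) is followed by intramolecular acylation of the aryllithium by the Weinreb amide (a Parham-type cyclisation), which closes ring C to 21.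

**Step 18 (new method).** The nucleophile is now large and dilute, so the aryne may be consumed by other pathways. The stereocentre of flavanone 2 may be eroded by base-induced ring opening while the second ring closes. The fallback uses known chemistry, sets out from keto ester 25 and phenol 1, and comes back at 33. Keto ester 25 is hydrogenated with the (S)-configured ligand to methyl (R)-3-(4-{[(S)-5,7-bis(benzyloxy)-2-[4-(benzyloxy)phenyl]-4-oxochroman-6-yl]oxy}phenyl)-3-hydroxypropanoate F4. A Mitsunobu reaction of F4 with 1 gives, with inversion, methyl (S)-3-[3,5-bis(benzyloxy)phenoxy]-3-(4-{[(S)-5,7-bis(benzyloxy)-2-[4-(benzyloxy)phenyl]-4-oxochroman-6-yl]oxy}phenyl)propanoate F5. Neutral ester cleavage with Me3SnOH gives (S)-3-[3,5-bis(benzyloxy)phenoxy]-3-(4-{[(S)-5,7-bis(benzyloxy)-2-[4-(benzyloxy)phenyl]-4-oxochroman-6-yl]oxy}phenyl)propanoic acid F6. Intramolecular Friedel–Crafts acylation of F6 (trifluoroacetic anhydride, CH2Cl2, 0 °C), ortho to the ether oxygen of the phloroglucinol ring, gives 33.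

**Step 15.** The chromanone carbonyl may be reduced alongside the keto ester. The electron-rich benzylic carbinol may undergo solvolysis in warm, slightly acidic methanol. Incomplete facial selectivity would leave a diastereomer that is hard to separate. The fallback sets out from aldehyde 22 and comes back at 26. A catalytic enantioselective Mukaiyama acetate aldol addition of 1-methoxy-1-(trimethylsilyloxy)ethene to 22 is run under a chiral titanium tetraisopropoxide–binaphthol-type Lewis acid, with the catalyst enantiomer chosen for the (S) adduct. It gives silyl ether 31 directly; mild acid converts 31 into 26, or 31 is taken straight into step 18. Steps 13–15 are bypassed.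

**Step 1.** Formylation ortho instead of para to the hydroxyl (poor regioselectivity) or double formylation would cut the supply of 3. The fallback sets out from 1 and comes back at 6. Teuber oxidation of 1 with (KSO3)2NO gives 2,6-bis(benzyloxy)-1,4-benzoquinone F7. Reduction with Na2S2O4 gives 2,6-bis(benzyloxy)benzene-1,4-diol F8. Monoallylation of F8 at the less hindered, more acidic hydroxyl (allyl bromide, one equivalent, K2CO3, acetone) gives 6.

**Step 19.** Over-reduction is the risk: hydrogenolysis of a benzylic C2–O1 bond to a dihydrochalcone, or reduction of a C4 carbonyl, before the last benzyl ether has gone. The fallback sets out from 33 and comes back at 34. Non-reductive Lewis-acid debenzylation with BCl3 and pentamethylbenzene (CH2Cl2, −78 °C) transfers the benzyl groups to the arene scavenger.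

## Further compounds

F1 | step 11 | methyl (R)-3-[4-(benzyloxy)phenyl]-3-hydroxypropanoate | COC(=O)C[C@H](c1ccc(OCc2ccccc2)cc1)O
F2 | step 11 | (R)-3-[4-(benzyloxy)phenyl]-3-hydroxy-N-methoxy-N-methylpropanamide | CON(C)C(=O)C[C@H](c1ccc(OCc2ccccc2)cc1)O
F3 | step 11 | (S)-3-{2-bromo-3,5-bis(benzyloxy)-4-[4-(1,3-dioxolan-2-yl)phenoxy]phenoxy}-3-[4-(benzyloxy)phenyl]-N-methoxy-N-methylpropanamide | CON(C)C(=O)C[C@@H](c1ccc(OCc2ccccc2)cc1)Oc1cc(OCc2ccccc2)c(Oc2ccc(C3OCCO3)cc2)c(OCc2ccccc2)c1Br
F4 | step 18 | methyl (R)-3-(4-{[(S)-5,7-bis(benzyloxy)-2-[4-(benzyloxy)phenyl]-4-oxochroman-6-yl]oxy}phenyl)-3-hydroxypropanoate | COC(=O)C[C@H](c1ccc(Oc2c(OCc3ccccc3)cc3c(c2OCc2ccccc2)C(=O)C[C@@H](c2ccc(OCc4ccccc4)cc2)O3)cc1)O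
F5 | step 18 | methyl (S)-3-[3,5-bis(benzyloxy)phenoxy]-3-(4-{[(S)-5,7-bis(benzyloxy)-2-[4-(benzyloxy)phenyl]-4-oxochroman-6-yl]oxy}phenyl)propanoate | COC(=O)C[C@@H](c1ccc(Oc2c(OCc3ccccc3)cc3c(c2OCc2ccccc2)C(=O)C[C@@H](c2ccc(OCc4ccccc4)cc2)O3)cc1)Oc1cc(OCc2ccccc2)cc(OCc2ccccc2)c1
F6 | step 18 | (S)-3-[3,5-bis(benzyloxy)phenoxy]-3-(4-{[(S)-5,7-bis(benzyloxy)-2-[4-(benzyloxy)phenyl]-4-oxochroman-6-yl]oxy}phenyl)propanoic acid | OC(=O)C[C@@H](c1ccc(Oc2c(OCc3ccccc3)cc3c(c2OCc2ccccc2)C(=O)C[C@@H](c2ccc(OCc4ccccc4)cc2)O3)cc1)Oc1cc(OCc2ccccc2)cc(OCc2ccccc2)c1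
F0 | step 15 | none | none
F7 | step 1 | 2,6-bis(benzyloxy)-1,4-benzoquinone | O=C1C=C(OCc2ccccc2)C(=O)C(OCc2ccccc2)=C1
F8 | step 1 | 2,6-bis(benzyloxy)benzene-1,4-diol | Oc1cc(OCc2ccccc2)c(O)c(OCc2ccccc2)c1
F0 | step 19 | none | none
A1 | alternative 1 | penta(tert-butyldimethylsilyl) ether of the target | O=C1C[C@@H](c2ccc(Oc3c(O[Si](C)(C)C(C)(C)C)cc4c(c3O[Si](C)(C)C(C)(C)C)C(=O)C[C@@H](c3ccc(O[Si](C)(C)C(C)(C)C)cc3)O4)cc2)Oc2cc(O[Si](C)(C)C(C)(C)C)cc(O[Si](C)(C)C(C)(C)C)c21
A2 | alternative 1 | bis(diazomethyl ketone) with an ortho benzylic ether beside each diazoacetyl group, all five phenols as tert-butyldimethylsilyl ethers | [N-]=[N+]=CC(=O)c1c(O[Si](C)(C)C(C)(C)C)cc(O[Si](C)(C)C(C)(C)C)cc1OCc1ccc(Oc2c(O[Si](C)(C)C(C)(C)C)cc(OCc3ccc(O[Si](C)(C)C(C)(C)C)cc3)c(C(=O)C=[N+]=[N-])c2O[Si](C)(C)C(C)(C)C)cc1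
A3 | alternative 2 | 2′,4′,6′-trihydroxychalcone of flavanone 1 attached through its 4-oxygen to C6 of (S)-flavanone 2 | O=C(/C=C/c1ccc(Oc2c(O)cc3c(c2O)C(=O)C[C@@H](c2ccc(O)cc2)O3)cc1)c1c(O)cc(O)cc1O
A4 | alternative 2 | (E)-3-(4-{[(S)-5,7-dihydroxy-2-(4-hydroxyphenyl)-4-oxochroman-6-yl]oxy}phenyl)acrylic acid | OC(=O)/C=C/c1ccc(Oc2c(O)cc3c(c2O)C(=O)C[C@@H](c2ccc(O)cc2)O3)cc1
A5 | alternative 3 | methoxymethyl-protected target with ring B of flavanone 1 as a 1,4-cyclohexadiene | O=C1C[C@@H](C2=CCC(Oc3c(OCOC)cc4c(c3OCOC)C(=O)C[C@@H](c3ccc(OCOC)cc3)O4)=CC2)Oc2cc(OCOC)cc(OCOC)c21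
A6 | alternative 3 | (S)-2-ethynyl-5,7-bis(methoxymethoxy)chroman-4-one | O=C1C[C@@H](C#C)Oc2cc(OCOC)cc(OCOC)c21
A7 | alternative 3 | (S)-6-(buta-1,3-dien-2-yloxy)-5,7-bis(methoxymethoxy)-2-[4-(methoxymethoxy)phenyl]chroman-4-one | C=CC(=C)Oc1c(OCOC)cc2c(c1OCOC)C(=O)C[C@@H](c1ccc(OCOC)cc1)O2
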